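**No free target.** Target cannot be made in this flask without being attacked: reagent in the reaction phase goes for target with 35 M⁻¹ min⁻¹ and for substrate with 12 M⁻¹ min⁻¹, so the selectivity factor of 2.92 runs the wrong way. The shelter is the crystals, since over-reaction counts dissolved target, and I take dissolved target to sit near its solubility of 0.39 mM.

    reagent in the reaction phase ⇌ reagent in the second phase, rate k1*([reagent in the reaction phase] - [reagent in the second phase]/K1) per volume of the first phase (K1 = 2.2, k1 = 0.69 min⁻¹)
    substrate + reagent in the reaction phase → target (k2 = 12 M⁻¹ min⁻¹)
    reagent in the reaction phase + target → over-reacted product (k3 = 35 M⁻¹ min⁻¹)
    2 reagent in the reaction phase → self-condensation product (k4 = 7.3 M⁻¹ min⁻¹)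
    crystals ⇌ target, rate k5*(cs5 - [target]) while solid is left; crystals form when [target] > cs5 (cs5 = 0.39 mM, k5 = 7.9 min⁻¹)

substrate 20 mM; reagent in the second phase 4.00 equiv; time 40 min; volume of the second phase over the first 0.50

1. target and crystals together at 40 min, in percent of the substrate charged
2. the change that raises the amount of target and crystals together at 40 min, in percent of the substrate charged most ("none" if none brings more than 2 percentage points) (oak / ash / birch / larch / none)
3. amount of target and crystals together at 40 min, in percent of the substrate charged, after birch

- oak: doubling the dissolution coefficient of step 5, all else as stated
- ash: doubling the solubility in step 5, all else as stated
- birch: doubling the transfer coefficient of step 1, all else as stated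
- larch: doubling the amount of reagent in the second phase, all else as stated

- for target the crystals are counted in
- for a step with 2 of a species take k times the square, and two of it per event
- in the second phase: reagent in the second phase; everything else is in the first
- charges count per volume of the first phase; a concentration in a rate is the amount of a species over the volume of its own phase; every rate counts per litre of the first phase
- as a solid, counted per litre of solution: crystals
- run time (flask): 40 min

**Turned round.** What would have to be true for the yield to fall rather than rise? Over-reaction would have to outpace making. The ratio of those two rates is the selectivity factor times dissolved target over substrate, and the reagent cancels. With target at solubility, that ratio reaches one at the break-even substrate, solubility times selectivity factor: 1.14 mM, or 5.69% of this charge. With target held at solubility, reagent gains target above it and loses target below it. Each halving of substrate costs ln(2) times the break-even, 3.94% of the charge.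

**Counting halvings.** Transfer relaxes with a half-life of 0.526 min, short against the run, so I share the reagent between the phases at once, giving 38.1 mM in the reaction phase. Self-condensation, with the second phase refilling, halves that in 3.78 min, and I leave out the substrate's draw. That exposure gives 6.10 halvings, so I reckon that 1.46% of the substrate stays and 24.0% goes to over-reaction. Crystals lag behind the making of target, and I reckon that this excess of dissolved target, taken at half that reagent level, costs a further 8.44%. I commit to 66.0%. Oak halves the lag, ash doubles the price, larch adds halvings, and birch shortens an already short half-life, so I pick oak and expect birch to leave the yield alone.

The forecast gives 70%, oak, and 70% after birch, above my figure, with target that “crystallisation holds just above its solubility”.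

**The flask.** It gives 71.2%, oak first with 2.6 percentage points, and 71.0% after birch. In this flask target and crystals read 72.3% at 20.0 min, with substrate at 6.64%, still above the break-even share. The neighbour charged with 12 mM has its break-even at 9.50% of its charge. Its 5.9% of substrate left at 40.0 min prices over-reaction at 26.9%, and its over-reacted product reads 30.1%.

The constants used here were drawn at random within sensible limits; the rest is arithmetic.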